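Late in the blue flask, which is the flask asked about, target has stopped rising: it reads 51.7% at 5.00 min and 49.4% at 12.0 min, although substrate is still feeding it. Counting what is missing from the balance as isomer, the question turns round: what has to be true for target to climb again once the feed has faded?

For target ⇌ isomer, the back rate divided by the forward rate is Q/K, and time drops out. Here Q, the isomer-to-target ratio [isomer]/[target] standing in the flask, is compared with K, the value of Q at which the two directions balance. Target gains from this step when Q exceeds K, which is the approach to thermodynamic control.

Q = (100 − 49.4 − 6.7) / 49.4 = 0.889

Target fell while still being fed, so forward beat back in the blue flask, and K at 25 °C lies above this reading. The red run, with target still rising between its readings, gives no such bound at its lower temperature: its Q is 0.276 at 25.0 min, with 45.0% substrate still feeding target. These readings therefore leave the sign of K's change with temperature open.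

My reckoning is that waiting loses target, and that zeta loses the same, since leaving ligand stands in neither term of Q. Through this step, delta gains target if a rise of 15 K brings K below the Q then standing, which I expect to be at least the reading above. That test is the one I would put to the flask.

| setting | blue | red | flask |
|---|---|---|---|
| substrate | 0.80 M | 0.80 M | 0.80 M |
| partner | 3 equiv | 3 equiv | 3.00 equiv |
| protic impurity | 0.016 M | 0.016 M | 0.0160 M |
| temperature | 25 °C | 10 °C | 25 °C |
| remark | the very flask that is asked about, followed so far | run made earlier |  |
| time |  |  | 15 min |

| run | time / min | target / % | substrate / % |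
|---|---|---|---|
| blue | 1.00 | 19.3 | 79.8 |
| blue | 2.00 | 32.0 | 63.6 |
| blue | 5.00 | 51.7 | 32.6 |
| blue | 12.0 | 49.4 | 6.7 |
| red | 2.00 | 5.7 | 93.7 |
| red | 4.00 | 11.4 | 87.9 |
| red | 10.0 | 24.6 | 73.3 |
| red | 25.0 | 43.1 | 45.0 |

(readings scatter by 0.3 percentage points)

- delta: at 15 min raise the temperature by 15 K, then wait 5.0 min
- alpha: change nothing and wait 5.0 min more
- zeta: at 15 min take out 90% of the leaving ligand then present, then wait 5.0 min

- additions bring no volume worth counting
- reactions considered so far: substrate -> decomposition product; partner + protic impurity -> quenched reagent; partner + intermediate -> target; substrate <-> intermediate + leaving ligand; target <-> isomer of the product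

- target, in percent of the substrate first charged, at 15 min
- the option that brings most further target ("none" if no option brings more than 2 percentage points) (delta / alpha / zeta / none)
- target present, in percent of the substrate first charged, after delta
- target present, in percent of the substrate first charged, after zeta

The forecast gives 45%, none, 30% and 38.5%: “Heating speeds the approach to equilibrium”.

The flask gives 44.5%, and delta is best at 54.6%, a gain of 10 percentage points, while zeta gives 37.6%.

    substrate → decomposition product (k = 2.90 × 10⁻⁵ /s, Ea = 94.0 kJ/mol)
    partner + protic impurity → quenched reagent (k = 1.30 /M/s, Ea = 39.0 kJ/mol)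
    partner + intermediate → target (k = 16.0 /M/s, Ea = 41.0 kJ/mol)
    substrate ⇌ intermediate + leaving ligand (K = 0.00660 M, k = 0.00370 /s, Ea = 91.0 kJ/mol, ΔH = 31.0 kJ/mol)
    target ⇌ isomer of the product (K = 2.60, k = 0.00160 /s, Ea = 79.0 kJ/mol, ΔH = −60.0 kJ/mol)
    (constants at 25 °C)

The step gives off heat, with −60.0 kJ/mol. In the flask Q stands at 1.15 at 15 min, where the blue reading at 12.0 min gave 0.889, and that is 0.443 of K at 25 °C; left at that temperature, the flask holds 27.6% target at 1.0 h. The neighbour flask kept at 40 °C ends at Q = 0.816, lower than the flask's 1.15, with target at 54.6%.

(The data were generated by integration with constants of no real substance; the scatter is artificial.)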